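**Strategy.** The carbocycle of the azaphilone (C4a–C5–C6–C7–C8–C8a, isochromene numbering) holds an acyloin: the C6 ketone sits next to the oxygenated quaternary C7, itself flanked by the C8 ketone. The C6–C7 bond is made by a carbene-catalysed intramolecular crossed benzoin, which closes the carbocycle onto a preformed pyran and sets C7 (R) by catalyst control in one operation. The precursor is a monocyclic 4H-pyran-4-ylidene acetaldehyde (the C6 aldehyde) with a pyruvoyl group (C8 and C7 ketones) on the neighbouring ring carbon, assembled in one pot from an enaminone and an alkynone. Esterification with silylated orsellinic acid, desilylation and allylic oxidation finish the route.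

Key step: step 7

Remark: the sense of induction of the aminoindanol triazolium catalyst on this new substrate is assumed; both antipodes are available and the one that delivers the 7R ketol is used.

Step 1
Reactants: 1 3,3-dimethoxybutan-2-one
Product: 2 (E)-1-(dimethylamino)-4,4-dimethoxypent-1-en-3-one
Conditions: Me2NCH(OMe)2 (1.5 equiv), neat, 100 °C, MeOH distilled off
Reagents that add atoms: N,N-dimethylformamide dimethyl acetal, COC(OC)N(C)C
Why: Aminomethylenation of the only enolisable position (the methyl ketone) by the amide acetal should give the E push–pull enaminone; no stereocentre is formed.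

Step 2
Reactants: 3 (Z)-but-2-ene-1,4-diol
Product: 4 (Z)-4-{[tert-butyl(diphenyl)silyl]oxy}but-2-en-1-ol
Conditions: t-BuPh2SiCl (1 equiv), imidazole, diol (4 equiv), THF, 0 °C to rt
Reagents that add atoms: tert-butyl(chloro)diphenylsilane, CC(C)(C)[Si](Cl)(c1ccccc1)c1ccccc1
Why: Statistical mono-silylation of a symmetrical diol used in excess with a bulky silyl chloride should stop at the mono-ether; the Z alkene is untouched.

Step 3
Reactants: 4 (Z)-4-{[tert-butyl(diphenyl)silyl]oxy}but-2-en-1-ol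
Product: 5 (E)-4-{[tert-butyl(diphenyl)silyl]oxy}but-2-enal
Conditions: [C5H5NH][CrO3Cl] (pyridinium chlorochromate, 1.5 equiv), Celite, CH2Cl2, rt
Reagents that add atoms: none
Why: Chlorochromate oxidation of the allylic alcohol gives the enal, which under the mildly acidic conditions should isomerise to the thermodynamically preferred E geometry.

Step 4
Reactants: 6 4,4-diethoxybut-1-yne; 5 (E)-4-{[tert-butyl(diphenyl)silyl]oxy}but-2-enal
Product: 8 rac-(2E)-1-{[tert-butyl(diphenyl)silyl]oxy}-8,8-diethoxyoct-2-en-5-yn-4-ol, via lithium acetylide 7 (not isolated)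
Conditions: n-BuLi, THF, −78 °C; then 5, −78 °C; aq NH4Cl
Reagents that add atoms: none
Why: 1,2-Addition of a lithium acetylide to an enal at low temperature; the new carbinol centre is racemic and is erased in step 5.

Step 5
Reactants: 8 rac-(2E)-1-{[tert-butyl(diphenyl)silyl]oxy}-8,8-diethoxyoct-2-en-5-yn-4-ol
Product: 9 (2E)-1-{[tert-butyl(diphenyl)silyl]oxy}-8,8-diethoxyoct-2-en-5-yn-4-one
Conditions: MnO2 (activated, 15 equiv), CH2Cl2, rt
Reagents that add atoms: none
Why: MnO2 oxidation of a doubly activated (allylic and propargylic) alcohol should give the cross-conjugated alkynone under neutral conditions that leave the propargylic CH2 and the acetal alone.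

Step 6
Reactants: 9 (2E)-1-{[tert-butyl(diphenyl)silyl]oxy}-8,8-diethoxyoct-2-en-5-yn-4-one; 2 (E)-1-(dimethylamino)-4,4-dimethoxypent-1-en-3-one
Product: 12 2-[2-[(1E)-3-{[tert-butyl(diphenyl)silyl]oxy}prop-1-en-1-yl]-5-(2-oxopropanoyl)-4H-pyran-4-ylidene]acetaldehyde, via aminodienone 10 (not isolated), via pyrylium salt 11 (not isolated)
Conditions: toluene/AcOH (5:1), 50 °C; then CF3CO2H/H2O (9:1), CH2Cl2, 0 °C to rt; quench into pH 5 buffer
Reagents that add atoms: water, O
Why: Proposed new method: the nucleophilic α-carbon of enaminone 2 should add to the β-carbon of alkynone 9, as in the first stage of the Bohlmann–Rahtz pyridine synthesis, to give aminodienone 10; because the nitrogen is tertiary, the dienone oxygen closes onto the protonated enaminone carbon (oxa-6π or 6-exo-trig addition–elimination) with loss of dimethylamine to give pyrylium salt 11, a closure known for 5-aminopenta-2,4-dienones in acid; aqueous CF3CO2H then cleaves acetal and ketal, and loss of a proton from the 4-(2-hydroxyvinyl)pyrylium ion gives neutral 12; the regiochemistry is fixed because only the former alkynone oxygen can displace the amine, and the strongly acidic medium keeps the ring closed as the pyrylium ion; closest known reaction types: Bohlmann–Rahtz heteroannulation and pyrylium formation from 1,5-dicarbonyl equivalents.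

Step 7
Reactants: 12 2-[2-[(1E)-3-{[tert-butyl(diphenyl)silyl]oxy}prop-1-en-1-yl]-5-(2-oxopropanoyl)-4H-pyran-4-ylidene]acetaldehyde
Product: 13 (7R)-3-[(1E)-3-{[tert-butyl(diphenyl)silyl]oxy}prop-1-en-1-yl]-7-hydroxy-7-methyl-6H-isochromene-6,8(7H)-dione
Conditions: (5aS,10bR)-2-mesityl-5a,10b-dihydro-4H,6H-indeno[2,1-b][1,2,4]triazolo[4,3-d][1,4]oxazin-2-ium chloride (15 mol%), DBU (15 mol%), toluene (0.02 M), 4 Å MS, rt
Reagents that add atoms: none
Why: The triazolylidene adds to the C6 aldehyde of 12 and proton transfer gives the Breslow intermediate, whose nucleophilic C6 attacks the C7 carbonyl of the pyruvoyl group; proton transfer and loss of the carbene release the tertiary α-ketol. The closest known reaction type is the enantioselective intramolecular crossed aldehyde–ketone benzoin cyclisation to six-membered tertiary acyloins with aminoindanol-derived triazolium salts. The carbocycle C4a–C5–C6–C7–C8–C8a closes in the 6-exo-trig mode onto the ketone, the push–pull exocyclic C4a=C5 bond rotating freely to bring the aldehyde next to the pyruvoyl group. C7 is the only new stereocentre and is set by the catalyst, whose indane wall leaves one enantiotopic face of the C7 ketone open to the Breslow carbon. The step needs C7 over C8 selectivity (C8 is a vinylogous ester carbonyl and its attack would give a strained five-membered ring), acyl-anion over homoenolate reactivity (the β-carbon C4a is a fully substituted ring carbon that cannot reach C7) and a single aldehyde, which the silyl-masked side chain and the absence of acidic hydrogen at C8a secure.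

Step 8
Reactants: 14 orsellinic acid (2,4-dihydroxy-6-methylbenzoic acid)
Product: 15 tert-butyldimethylsilyl 2,4-bis{[tert-butyl(dimethyl)silyl]oxy}-6-methylbenzoate
Conditions: t-BuMe2SiCl (3.5 equiv), imidazole, DMF, rt
Reagents that add atoms: tert-butyl(chloro)dimethylsilane, CC(C)(C)[Si](C)(C)Cl
Why: Exhaustive silylation should convert both phenols into silyl ethers and the acid into its silyl ester.

Step 9
Reactants: 15 tert-butyldimethylsilyl 2,4-bis{[tert-butyl(dimethyl)silyl]oxy}-6-methylbenzoate; 13 (7R)-3-[(1E)-3-{[tert-butyl(diphenyl)silyl]oxy}prop-1-en-1-yl]-7-hydroxy-7-methyl-6H-isochromene-6,8(7H)-dione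
Product: 17 (7R)-3-[(1E)-3-{[tert-butyl(diphenyl)silyl]oxy}prop-1-en-1-yl]-7-methyl-6,8-dioxo-7,8-dihydro-6H-isochromen-7-yl 2,4-bis{[tert-butyl(dimethyl)silyl]oxy}-6-methylbenzoate, via acid chloride 16 (not isolated)
Conditions: (COCl)2, DMF (cat.), CH2Cl2, 0 °C to rt; evaporate; then 13, DMAP, Et3N, CH2Cl2, 0 °C to rt
Reagents that add atoms: none
Why: The silyl ester should be converted into the acid chloride under neutral conditions that spare the aryl silyl ethers, and DMAP-catalysed acylation of the tertiary α-ketol then forms the ester; the quaternary C7 cannot epimerise.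

Step 10
Reactants: 17 (7R)-3-[(1E)-3-{[tert-butyl(diphenyl)silyl]oxy}prop-1-en-1-yl]-7-methyl-6,8-dioxo-7,8-dihydro-6H-isochromen-7-yl 2,4-bis{[tert-butyl(dimethyl)silyl]oxy}-6-methylbenzoate
Product: 18 (7R)-3-[(1E)-3-hydroxyprop-1-en-1-yl]-7-methyl-6,8-dioxo-7,8-dihydro-6H-isochromen-7-yl 2,4-dihydroxy-6-methylbenzoate
Conditions: HF·pyridine, pyridine, THF, 0 °C to rt
Reagents that add atoms: none
Why: Buffered fluoride should cleave both aryl silyl ethers and the primary silyl ether without the basic conditions that would open the pyran or shift the ester.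

Step 11
Reactants: 18 (7R)-3-[(1E)-3-hydroxyprop-1-en-1-yl]-7-methyl-6,8-dioxo-7,8-dihydro-6H-isochromen-7-yl 2,4-dihydroxy-6-methylbenzoate
Product: 19 (7R)-7-methyl-6,8-dioxo-3-[(1E)-3-oxoprop-1-en-1-yl]-7,8-dihydro-6H-isochromen-7-yl 2,4-dihydroxy-6-methylbenzoate
Conditions: MnO2 (activated, 10 equiv), CH2Cl2, rt
Reagents that add atoms: none
Why: MnO2 should oxidise only the primary allylic alcohol to the E enal; the ester-deactivated phenols and the tertiary ester are expected to survive.

**Compound list**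

1 | 3,3-dimethoxybutan-2-one | CC(=O)C(C)(OC)OC | starting material
2 | (E)-1-(dimethylamino)-4,4-dimethoxypent-1-en-3-one | CN(C)/C=C/C(=O)C(C)(OC)OC | intermediate
3 | (Z)-but-2-ene-1,4-diol | OC/C=C\CO | starting material
4 | (Z)-4-{[tert-butyl(diphenyl)silyl]oxy}but-2-en-1-ol | OC/C=C\CO[Si](c1ccccc1)(c1ccccc1)C(C)(C)C | intermediate
5 | (E)-4-{[tert-butyl(diphenyl)silyl]oxy}but-2-enal | O=C/C=C/CO[Si](c1ccccc1)(c1ccccc1)C(C)(C)C | intermediate
6 | 4,4-diethoxybut-1-yne | C#CCC(OCC)OCC | starting material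
7 | (4,4-diethoxybut-1-yn-1-yl)lithium | [Li]C#CCC(OCC)OCC | intermediate
8 | rac-(2E)-1-{[tert-butyl(diphenyl)silyl]oxy}-8,8-diethoxyoct-2-en-5-yn-4-ol | CCOC(CC#CC(O)/C=C/CO[Si](c1ccccc1)(c1ccccc1)C(C)(C)C)OCC | intermediate
9 | (2E)-1-{[tert-butyl(diphenyl)silyl]oxy}-8,8-diethoxyoct-2-en-5-yn-4-one | CCOC(CC#CC(=O)/C=C/CO[Si](c1ccccc1)(c1ccccc1)C(C)(C)C)OCC | intermediate
10 | (8E)-10-{[tert-butyl(diphenyl)silyl]oxy}-5-(2,2-diethoxyethyl)-4-[(dimethylamino)methylidene]-2,2-dimethoxydeca-5,8-diene-3,7-dione (aminodienone; geometry of the two new double bonds not fixed) | CCOC(CC(=CC(=O)/C=C/CO[Si](c1ccccc1)(c1ccccc1)C(C)(C)C)C(=CN(C)C)C(=O)C(C)(OC)OC)OCC | intermediate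
11 | 2-[(1E)-3-{[tert-butyl(diphenyl)silyl]oxy}prop-1-en-1-yl]-4-(2,2-diethoxyethyl)-5-(2,2-dimethoxypropanoyl)pyrylium acetate | CCOC(Cc1cc(/C=C/CO[Si](c2ccccc2)(c2ccccc2)C(C)(C)C)[o+]cc1C(=O)C(C)(OC)OC)OCC.CC(=O)[O-] | intermediate
12 | 2-[2-[(1E)-3-{[tert-butyl(diphenyl)silyl]oxy}prop-1-en-1-yl]-5-(2-oxopropanoyl)-4H-pyran-4-ylidene]acetaldehyde (exocyclic C=C drawn with CHO on the acyl side; configurationally labile) | O=C/C=C1\C(C(=O)C(C)=O)=COC(/C=C/CO[Si](c2ccccc2)(c2ccccc2)C(C)(C)C)=C1 | intermediate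
13 | (7R)-3-[(1E)-3-{[tert-butyl(diphenyl)silyl]oxy}prop-1-en-1-yl]-7-hydroxy-7-methyl-6H-isochromene-6,8(7H)-dione | O[C@]1(C)C(=O)C=C2C=C(/C=C/CO[Si](c3ccccc3)(c3ccccc3)C(C)(C)C)OC=C2C1=O | intermediate
14 | orsellinic acid (2,4-dihydroxy-6-methylbenzoic acid) | Cc1cc(O)cc(O)c1C(=O)O | starting material
15 | tert-butyldimethylsilyl 2,4-bis{[tert-butyl(dimethyl)silyl]oxy}-6-methylbenzoate | Cc1cc(O[Si](C)(C)C(C)(C)C)cc(O[Si](C)(C)C(C)(C)C)c1C(=O)O[Si](C)(C)C(C)(C)C | intermediate
16 | 2,4-bis{[tert-butyl(dimethyl)silyl]oxy}-6-methylbenzoyl chloride | Cc1cc(O[Si](C)(C)C(C)(C)C)cc(O[Si](C)(C)C(C)(C)C)c1C(Cl)=O | intermediate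
17 | (7R)-3-[(1E)-3-{[tert-butyl(diphenyl)silyl]oxy}prop-1-en-1-yl]-7-methyl-6,8-dioxo-7,8-dihydro-6H-isochromen-7-yl 2,4-bis{[tert-butyl(dimethyl)silyl]oxy}-6-methylbenzoate | Cc1cc(O[Si](C)(C)C(C)(C)C)cc(O[Si](C)(C)C(C)(C)C)c1C(=O)O[C@]1(C)C(=O)C=C2C=C(/C=C/CO[Si](c3ccccc3)(c3ccccc3)C(C)(C)C)OC=C2C1=O | intermediate
18 | (7R)-3-[(1E)-3-hydroxyprop-1-en-1-yl]-7-methyl-6,8-dioxo-7,8-dihydro-6H-isochromen-7-yl 2,4-dihydroxy-6-methylbenzoate | Cc1cc(O)cc(O)c1C(=O)O[C@]1(C)C(=O)C=C2C=C(/C=C/CO)OC=C2C1=O | intermediate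
19 | (7R)-7-methyl-6,8-dioxo-3-[(1E)-3-oxoprop-1-en-1-yl]-7,8-dihydro-6H-isochromen-7-yl 2,4-dihydroxy-6-methylbenzoate (CNP0200982.1) | Cc1cc(O)cc(O)c1C(=O)O[C@]1(C)C(=O)C=C2C=C(/C=C/C=O)OC=C2C1=O | target

**Step count.** Total: 11 steps. Longest linear sequence: 9 steps (2, 3, 4, 5, 6, 7, 9, 10, 11).

**Steps most likely to fail**

Step 6 (Proposed new method). The tertiary enaminone may add too slowly to the internal alkynone, the alkynone may drift to an allenone or dienone, the ring may close through the wrong oxygen, or the pyranylidene may open and re-close to an isomeric pyran during the aqueous phase. The fallback uses known chemistry, sets out from 9 and 1 and returns at 12. Addition of HCl to 9 (LiCl, AcOH, rt) should give the β-chlorovinyl ketone (2E,5Z)-1-{[tert-butyl(diphenyl)silyl]oxy}-6-chloro-8,8-diethoxyocta-2,5-dien-4-one F1. Claisen formylation of 1 (HCO2Et, NaH, Et2O) gives sodium (E)-4,4-dimethoxy-3-oxopent-1-en-1-olate F2. Kochetkov C-ketovinylation of F2 with F1 (THF, rt) gives the 2-formyl-1,5-diketone F3, whose aldehyde–ketone pair is closed to the pyrylium ion by CF3CO2H/H2O, which also cleaves acetal and ketal to give 12.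

Step 7 (key step). Carbene addition to the electron-rich, vinylogous formyl group may be slow, the carbene may add reversibly at C1 of the pyran, or facial discrimination at the C7 ketone may be poor. The fallback keeps the C6–C7 ring closure but changes the oxidation level; it sets out from 12 and returns at 13. Transfer hydrogenation of the pyrylium form of 12 (diethyl 2,6-dimethyl-1,4-dihydropyridine-3,5-dicarboxylate, CF3CO2H, CH2Cl2) should deliver hydride to C4a and give the racemic 4H-pyran aldehyde F4, an ordinary aliphatic aldehyde. The same triazolium catalyst then closes the ring to the 4a,5-dihydro ketol F5. Dehydrogenation with DDQ (CH2Cl2, rt) restores the C4a=C5 bond and gives 13.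

Step 9. Acylation of the hindered tertiary α-ketol by a di-ortho-substituted benzoyl chloride may stall or be overtaken by decomposition of the acid chloride. The fallback replaces acid-chloride acylation by alkoxide opening of a salicylate acetonide; it sets out from 14 and 13 and returns at 18. Orsellinic acid 14 is converted (acetone, (CF3CO)2O, CF3CO2H) into 7-hydroxy-2,2,5-trimethyl-4H-1,3-benzodioxin-4-one F6 and silylated (t-BuMe2SiCl, imidazole) to the silyl ether F7. The sodium alkoxide of 13 (NaN(SiMe3)2, THF, −78 °C) opens F7 to the salicylate ester F8, which enters step 10 and gives 18.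

**Further compounds**

F1 | step 6 | (2E,5Z)-1-{[tert-butyl(diphenyl)silyl]oxy}-6-chloro-8,8-diethoxyocta-2,5-dien-4-one | CCOC(C/C(Cl)=C/C(=O)/C=C/CO[Si](c1ccccc1)(c1ccccc1)C(C)(C)C)OCC
F2 | step 6 | sodium (E)-4,4-dimethoxy-3-oxopent-1-en-1-olate | [Na+].[O-]/C=C/C(=O)C(C)(OC)OC
F3 | step 6 | (8E)-10-{[tert-butyl(diphenyl)silyl]oxy}-5-(2,2-diethoxyethyl)-4-formyl-2,2-dimethoxydeca-5,8-diene-3,7-dione | CCOC(CC(=CC(=O)/C=C/CO[Si](c1ccccc1)(c1ccccc1)C(C)(C)C)C(C=O)C(=O)C(C)(OC)OC)OCC
F4 | step 7 | rac-2-[2-[(1E)-3-{[tert-butyl(diphenyl)silyl]oxy}prop-1-en-1-yl]-5-(2-oxopropanoyl)-4H-pyran-4-yl]acetaldehyde | O=CCC1C=C(/C=C/CO[Si](c2ccccc2)(c2ccccc2)C(C)(C)C)OC=C1C(=O)C(C)=O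
F5 | step 7 | (7R)-3-[(1E)-3-{[tert-butyl(diphenyl)silyl]oxy}prop-1-en-1-yl]-7-hydroxy-7-methyl-4a,5-dihydro-6H-isochromene-6,8(7H)-dione (mixture at C4a) | O[C@]1(C)C(=O)CC2C=C(/C=C/CO[Si](c3ccccc3)(c3ccccc3)C(C)(C)C)OC=C2C1=O
F6 | step 9 | 7-hydroxy-2,2,5-trimethyl-4H-1,3-benzodioxin-4-one | Cc1cc(O)cc2c1C(=O)OC(C)(C)O2
F7 | step 9 | 7-{[tert-butyl(dimethyl)silyl]oxy}-2,2,5-trimethyl-4H-1,3-benzodioxin-4-one | Cc1cc(O[Si](C)(C)C(C)(C)C)cc2c1C(=O)OC(C)(C)O2
F8 | step 9 | (7R)-3-[(1E)-3-{[tert-butyl(diphenyl)silyl]oxy}prop-1-en-1-yl]-7-methyl-6,8-dioxo-7,8-dihydro-6H-isochromen-7-yl 4-{[tert-butyl(dimethyl)silyl]oxy}-2-hydroxy-6-methylbenzoate | Cc1cc(O[Si](C)(C)C(C)(C)C)cc(O)c1C(=O)O[C@]1(C)C(=O)C=C2C=C(/C=C/CO[Si](c3ccccc3)(c3ccccc3)C(C)(C)C)OC=C2C1=O
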